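**Structural features**

The target is an unsymmetrical biflavonoid ether. A (2S)-flavanone (rings A, C and B; 5-OH, 7-OMe, 4'-OH) is bonded at C6, through one oxygen, to C4''' of the phenylene ring of a 5,7-dihydroxyflavone. The halves are joined only by the diaryl ether C6–O–C4''', and the flavone core is joined to its phenylene ring by the C2''–C1''' bond. The single stereocentre is C2 of the flavanone, which has no stereogenic neighbour. It is benzylic, carries the ring oxygen and lies β to the C4 ketone, so base can open ring C by E1cB to the achiral 2'-hydroxychalcone and reclose it as the racemate. Other fragile features are the four phenols (5-OH is chelated to C4=O), the benzylic C2–O1 bond (hydrogenolysis, Lewis acids) and the flavone enone. The real difficulty is the ether oxygen on C6: this carbon is flanked by the oxygenated carbons C5 and C7 of an electron-rich ring, so an aryl–oxygen coupling would have to be forced at a doubly ortho-substituted position, and 5-OH/7-OMe and C6/C8 would still have to be differentiated. The key step exploits the fact that C5–C6–C7–C8 of ring A has the oxidation pattern of an acetoacetate (ester carbon, α-carbon, ketone carbon, methyl). The C6–O bond can therefore be made by SN2 at the α-carbon of a β-keto ester, and ring A is then completed by [4+2] addition of the derived diene to the C5=C6 bond of an enantiopure dihydropyranone that already is ring C.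

**Logic of the disconnections**

21 ⇒ 20. The three O–CH2Ph bonds at O4', O5'' and O7'' are cut. The phenols that would quench an organometallic partner or direct metalation elsewhere stay masked until the end, and one neutral operation releases all of them. The forward step must not reduce the flavone C2''=C3'' bond or the C4 ketone, and must not cleave the benzylic C2–O1 bond.

20 ⇒ 14 + 18 (through 19). The C2''–C1''' bond between the flavone core and its phenylene ring is cut. This is the most convergent cut: the complete flavone arrives in one sp2–sp2 coupling and the molecule falls into two halves of similar size. The forward step needs metalation of 18 at C2'' only, a coupling that tolerates the chelated 5-OH of 14 (left free, because silylating this hindered, hydrogen-bonded phenol would cost two steps and expose C2 to base), and no free strong base near C2.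

18 ⇒ 16 (through 17) ⇒ 15. The O1''–C2'' and C2''–C3'' bonds are cut (one carbon inserted between the acetyl methyl and the ortho phenol), then the two benzyl ethers. This reduces the chromone to a commercial acetophenone. The benzylation must spare the chelated ortho hydroxyl that later closes the pyranone.

14 ⇒ 6 + 11. The C4a–C5 and C8–C8a bonds are cut, so ring A disappears. The hindered C6–O ether, the 5-OH/7-OMe differentiation and the C6/C8 regiochemistry are all transferred to an acyclic diene, and the stereocentre is carried by a small, separately made ring C. The forward step needs a concerted, Lewis-acid-free cycloaddition with the diene CH2 terminus on the enone β-carbon, followed by aromatisation without base.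

11 ⇒ 10 ⇒ 7 + 8 (through 9). First the C5–Br bond is cut, then C2–C3 and O1–C6. The bromine is both the activating and the leaving group, and it is put on last so that the asymmetric step runs on the simplest substrates. The forward steps need a catalyst that fixes the C2 configuration, and a bromination without base, because the C3 enolate of 10 or 11 can expel O1.

6 ⇒ 4 (through 5) ⇒ 3 ⇒ 1 + 2. The O–Si bond (γ-deprotonation and O-silylation) is cut, then the enol ether O–CH3/C7–O bond back to the ketone, then the sp3 C–O bond that becomes C6–O. Every ring-A heteroatom is then in place on a four-carbon chain made from two commercial compounds. The forward steps need O-alkylation of the phenol at an unhindered secondary carbon and an amide base that leaves the C–I bond alone.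

**Other disconnections considered**

Alternative 1: The cut removes the phenylene ring (C2'''–C3''' and C4'''–C5''') while keeping the ether C–O bond. Forward, aryl ethynyl ether A1 would add with inverse electron demand across C3 and C6 of pyranone ester A2. Decarboxylation of the bridged adduct would give the para-aryloxy benzoate A3, with the nucleophilic terminal alkyne carbon matched to C6 of A2.
- In favour: the ether oxygen is again attached before the ring exists, so on the central problem this plan is the equal of the chosen one. Its pericyclic step is closer to established alkoxyalkyne/pyranone chemistry, so on mechanistic risk it is the better of the two.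
- Against: it builds the unhindered, trivially available ring and leaves ring A symmetric (two methoxy groups). The flavanone would still need C-acylation, condensation, a late enantioselective oxa-Michael closure and a selective demethylation at O5, and the flavone would have to be grown from the ester under strongly basic conditions that a flavanone does not survive.
- Step economy: roughly ten operations would follow A3, against two after 14 in the chosen plan, and the stereocentre would be set late by a less dependable method.

Alternative 2: The cut is C4a''–C5'' of the flavone; its phloroglucinol ring would be folded from the pyranone-bearing acyl Meldrum's acid A4. Forward, thermolysis would give an acylketene whose dienol form closes onto the pyranone α-carbon (6π closure/C-acylation), and tautomerisation would give the 5,7-dihydroxyflavone A5.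
- In favour: the flavone hydroxyls appear unprotected under neutral conditions, a point on which it is better than the chosen plan, which carries two benzyl groups on 18. The level of precedent (ketene-based resorcinol syntheses) is about equal to that of the chosen key step.
- Against: the strategic step is spent on the easy ring. The hindered diaryl ether must already be present in A4, ring A is again symmetric, and the flavanone would have to be built and desymmetrised in the presence of free flavone phenols. A4 itself needs several steps, and the acylketene can also dimerise or be O-acylated.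
- Step economy: clearly worse. On structure it does not address the crowded C6–O bond at all.

Alternative 3: The cuts are O1''–C8a'', C4''–C4a'' and O1''–C2''. Forward, fluoride would release the aryne from silyl triflate A7, and the carboxylate of arylpropiolic acid A6 would add at the aryne carbon remote from the adjacent benzyloxy group. The aryl anion would take the acyl carbon, and the freed phenoxide would add 6-endo to the ynone to give flavone A8.
- In favour: three bonds and the pyranone ring form in one mild operation with regiochemistry set by the alkoxy group. In convergence it equals the Negishi coupling of the chosen plan, and because no stereocentre exists at that stage it is better on configurational safety of the coupling itself.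
- Against: the diaryl ether of A6 must be made beforehand by an unspecified hindered coupling and A7 needs several steps. 5-exo closure to an aurone can compete. The symmetric ring A leaves the same late flavanone problems as in alternatives 1 and 2.
- Step economy: worse overall. Mechanistically it is better precedented than the chosen key step, but it solves a part of the molecule that the chosen plan handles with a standard cross-coupling.

Key step: step 6

Assumption: the facial sense of the BINOL–titanium catalyst in step 4 is taken as (S)-BINOL giving (S)-10; the sign is to be checked on 10, and the antipodal ligand used if it is opposite, with nothing else changed.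

**Route**

Step 1
Reactants: 1 4-iodophenol; 2 methyl 2-chloro-3-oxobutanoate
Product: 3 methyl 2-(4-iodophenoxy)-3-oxobutanoate
Conditions: K2CO3 (1.1 equiv), acetone, 56 °C; dilute HCl work-up
Reagents that add atoms: none
Why: Williamson-type O-alkylation of the phenoxide at the doubly activated secondary chloride (SN2); this makes the future C6–O bond at an unhindered sp3 carbon, and the aryl iodide is inert to carbonate.

Step 2
Reactants: 3 methyl 2-(4-iodophenoxy)-3-oxobutanoate
Product: 4 methyl 2-(4-iodophenoxy)-3-methoxybut-2-enoate (E/Z mixture)
Conditions: HC(OMe)3, TsOH·H2O (cat.), MeOH, 23 to 50 °C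
Reagents that add atoms: trimethyl orthoformate COC(OC)OC
Why: Acid-catalysed ketalisation and loss of methanol gives the methyl enol ether of the β-keto ester; catalytic acid at mild temperature avoids cyclodehydration onto the aryl ring, and the double-bond geometry is irrelevant because it is lost in the next step.

Step 3
Reactants: 4 methyl 2-(4-iodophenoxy)-3-methoxybut-2-enoate
Product: 6 (1E)-2-(4-iodophenoxy)-1,3-dimethoxy-1-(trimethylsilyloxy)buta-1,3-diene, via lithium dienolate 5 (not isolated)
Conditions: LiN(iPr)2 (1.1 equiv), THF, −78 °C; Me3SiCl (1.3 equiv), −78 to 0 °C; evaporate, pentane, filter under argon, use crude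
Reagents that add atoms: chlorotrimethylsilane C[Si](C)(C)Cl
Why: Kinetic γ-deprotonation of the β-methoxy acrylate and O-silylation of the dienolate is the standard preparation of 1,3-dialkoxy-1-silyloxybutadienes (vinylketene acetals); at −78 °C the hindered amide should not attack the C–I bond, and the ketene acetal geometry is immaterial.

Step 4
Reactants: 7 4-(benzyloxy)benzaldehyde; 8 trans-1-methoxy-3-(trimethylsilyloxy)buta-1,3-diene
Product: 10 (S)-2-[4-(benzyloxy)phenyl]-2,3-dihydro-4H-pyran-4-one, via silylated aldol adduct 9 (not isolated)
Conditions: (S)-BINOL (20 mol %), Ti(OiPr)4 (10 mol %), CF3CO2H (cat.), 4 Å MS, Et2O, −20 °C; then CF3CO2H, CH2Cl2, 0 °C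
Reagents that add atoms: none
Why: BINOL–titanium-catalysed Mukaiyama aldol addition followed by acid cyclisation (formal hetero-Diels–Alder); the chiral titanium BINOLate blocks one face of the bound aldehyde so the diene terminus sets C2 as (S) in 9, and the acid then closes O1–C6 with loss of methanol without touching C2.

Step 5
Reactants: 10 (S)-2-[4-(benzyloxy)phenyl]-2,3-dihydro-4H-pyran-4-one
Product: 11 (S)-5-bromo-2-[4-(benzyloxy)phenyl]-2,3-dihydro-4H-pyran-4-one
Conditions: N-bromosuccinimide (1.05 equiv), CH2Cl2, 0 to 23 °C, dark
Reagents that add atoms: N-bromosuccinimide O=C1CCC(=O)N1Br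
Why: Electrophilic α-bromination of the vinylogous ester (the enol ether carbon C5 attacks bromine, proton loss restores the enone); no base is present, so the C3 enolate that could expel O1 and scramble C2 is never formed.

Step 6
Reactants: 6 (1E)-2-(4-iodophenoxy)-1,3-dimethoxy-1-(trimethylsilyloxy)buta-1,3-diene; 11 (S)-5-bromo-2-[4-(benzyloxy)phenyl]-2,3-dihydro-4H-pyran-4-one
Product: 14 (S)-4'-O-benzyl-5-hydroxy-6-(4-iodophenoxy)-7-methoxyflavanone, via cis-fused bromo ketal cycloadduct 12 (not isolated), via 5-O-trimethylsilyl flavanone 13 (not isolated)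
Conditions: 6 (2.0 equiv), PhMe (1 M), 85 °C; then SiO2, CH2Cl2, 23 °C; then 1 M HCl, THF, 23 °C
Reagents that add atoms: none
Why: Proposed new method: the terminal CH2 of the electron-rich diene 6 (largest HOMO coefficient) bonds to the β-carbon C6 of bromoenone 11 and the acetal carbon bonds to the bromine-bearing C5, in a thermal, asynchronous normal-demand [4+2] that gives the cis-fused adduct 12. The closest known reaction type is the cycloaddition–aromatisation of 1,3-dialkoxy-1-silyloxybutadienes with halogenated quinones, α-halo enones and acceptor-substituted chromones; new here are the 2-aryloxy diene and the β-oxygenated (vinylogous ester) bromoenone. Ring A is the only ring closed, as a six-membered carbocycle formed by concerted suprafacial addition across the future C4a–C8a bond and fused to the existing ring C. No lasting stereocentre is made: the three new sp3 centres of 12 (C4a, C5, C8a) become planar on aromatisation, and C2 is a spectator because no base and no enolate are present. On silica the allylic ketal ionises and loses methanol (C5–OMe with a C8 proton), then the now allylic α-keto C4a–Br leaves with the C8a proton, driven by formation of the arene; dilute acid cleaves the silyl ether of 13 to the chelated phenol 14. The step needs regioselectivity (diene CH2 to the enone β-carbon, reinforced by bromine directing the acetal carbon to C4a) and selectivity for the concerted path over a Mukaiyama–Michael addition, which the absence of any Lewis acid secures, since only a stepwise enolate could expel O1. Bromine lowers the LUMO of the otherwise sluggish dienophile and supplies the unsaturation needed for aromatisation.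

Step 7
Reactants: 15 1-(2,4,6-trihydroxyphenyl)ethanone
Product: 16 1-[2,4-bis(benzyloxy)-6-hydroxyphenyl]ethanone
Conditions: BnBr (2.05 equiv), K2CO3 (2.2 equiv), DMF, 23 °C
Reagents that add atoms: benzyl bromide BrCc1ccccc1
Why: Selective Williamson benzylation; with two equivalents the para and one ortho phenoxide are alkylated, while the hydroxyl hydrogen-bonded to the acetyl group is the least nucleophilic and remains free.

Step 8
Reactants: 16 1-[2,4-bis(benzyloxy)-6-hydroxyphenyl]ethanone
Product: 18 5,7-bis(benzyloxy)-4H-chromen-4-one, via enaminone 17 (not isolated)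
Conditions: Me2NCH(OMe)2 (2 equiv), PhMe, 95 °C; evaporate; then conc. HCl, CH2Cl2, 23 °C
Reagents that add atoms: N,N-dimethylformamide dimethyl acetal COC(OC)N(C)C
Why: Condensation of the methyl ketone with the amide acetal gives enaminone 17; acid then triggers oxa-Michael addition of the free phenol and loss of dimethylamine (the enaminone route to 2,3-unsubstituted chromones).

Step 9
Reactants: 18 5,7-bis(benzyloxy)-4H-chromen-4-one; 14 (S)-4'-O-benzyl-5-hydroxy-6-(4-iodophenoxy)-7-methoxyflavanone
Product: 20 (2S)-2-[4-(benzyloxy)phenyl]-6-{4-[5,7-bis(benzyloxy)-4-oxo-4H-chromen-2-yl]phenoxy}-5-hydroxy-7-methoxychroman-4-one, via chromon-2-ylzinc chloride 19 (not isolated)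
Conditions: 18 (2.3 equiv), TMPZnCl·LiCl (2.2 equiv), THF, 25 °C; then 14 (1.0 equiv), Pd(OAc)2 (4 mol %), SPhos (8 mol %), THF, 25 to 40 °C; aq. NH4Cl
Reagents that add atoms: none
Why: The magnesium-free zinc amide should remove the most acidic vinylic proton of the chromone, C2''–H next to the ring oxygen, and Negishi cross-coupling (oxidative addition of zerovalent palladium into C–I, transmetalation, reductive elimination) forms C2''–C1'''. The biaryl phosphine catalyst is the type used for halides bearing acidic protons, so the chelated 5-OH can stay free; 18 is kept in excess over the amide so that no free zinc amide reaches the flavanone, and C2 should keep its configuration.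

Step 10
Reactants: 20 (2S)-2-[4-(benzyloxy)phenyl]-6-{4-[5,7-bis(benzyloxy)-4-oxo-4H-chromen-2-yl]phenoxy}-5-hydroxy-7-methoxychroman-4-one
Product: 21 (2S)-6-[4-(5,7-dihydroxy-4-oxo-4H-chromen-2-yl)phenoxy]-5-hydroxy-2-(4-hydroxyphenyl)-7-methoxychroman-4-one
Conditions: H2 (1 atm), 10% Pd/C, THF–MeOH, 23 °C, monitored and stopped at full debenzylation
Reagents that add atoms: none
Why: Heterogeneous hydrogenolysis of the three aryl benzyl ethers; at one atmosphere and ambient temperature these primary benzylic C–O bonds should cleave much faster than the flavone double bond, the aryl ketone or the secondary benzylic C2–O1 bond, and the neutral medium leaves C2 untouched.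

**Compound list**

1 | 4-iodophenol | Oc1ccc(I)cc1 | starting material
2 | methyl 2-chloro-3-oxobutanoate | COC(=O)C(Cl)C(C)=O | starting material
3 | methyl 2-(4-iodophenoxy)-3-oxobutanoate | COC(=O)C(Oc1ccc(I)cc1)C(C)=O | intermediate
4 | methyl 2-(4-iodophenoxy)-3-methoxybut-2-enoate (E/Z mixture) | COC(=O)C(Oc1ccc(I)cc1)=C(C)OC | intermediate
5 | lithium dienolate of 4 (lithium 2-(4-iodophenoxy)-1,3-dimethoxybuta-1,3-dien-1-olate) | C=C(OC)C(Oc1ccc(I)cc1)=C(OC)O[Li] | intermediate (not isolated)
6 | (1E)-2-(4-iodophenoxy)-1,3-dimethoxy-1-(trimethylsilyloxy)buta-1,3-diene | C=C(OC)/C(Oc1ccc(I)cc1)=C(/OC)O[Si](C)(C)C | intermediate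
7 | 4-(benzyloxy)benzaldehyde | O=Cc1ccc(OCc2ccccc2)cc1 | starting material
8 | trans-1-methoxy-3-(trimethylsilyloxy)buta-1,3-diene | CO/C=C/C(=C)O[Si](C)(C)C | starting material
9 | (S,E)-5-[4-(benzyloxy)phenyl]-1-methoxy-5-(trimethylsilyloxy)pent-1-en-3-one | CO/C=C/C(=O)C[C@@H](c1ccc(OCc2ccccc2)cc1)O[Si](C)(C)C | intermediate (not isolated)
10 | (S)-2-[4-(benzyloxy)phenyl]-2,3-dihydro-4H-pyran-4-one | O=C1C[C@@H](c2ccc(OCc3ccccc3)cc2)OC=C1 | intermediate
11 | (S)-5-bromo-2-[4-(benzyloxy)phenyl]-2,3-dihydro-4H-pyran-4-one | O=C1C[C@@H](c2ccc(OCc3ccccc3)cc2)OC=C1Br | intermediate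
12 | (2S)-2-[4-(benzyloxy)phenyl]-4a-bromo-6-(4-iodophenoxy)-5,7-dimethoxy-5-(trimethylsilyloxy)-2,3,4a,5,8,8a-hexahydro-4H-chromen-4-one (cis ring fusion, mixture at C4a, C5, C8a) | COC1=C(Oc2ccc(I)cc2)C(OC)(O[Si](C)(C)C)C2(Br)C(=O)C[C@@H](c3ccc(OCc4ccccc4)cc3)OC2C1 | intermediate (not isolated)
13 | (S)-4'-O-benzyl-6-(4-iodophenoxy)-7-methoxy-5-(trimethylsilyloxy)flavanone | COc1cc2c(c(O[Si](C)(C)C)c1Oc1ccc(I)cc1)C(=O)C[C@@H](c1ccc(OCc3ccccc3)cc1)O2 | intermediate (not isolated)
14 | (S)-4'-O-benzyl-5-hydroxy-6-(4-iodophenoxy)-7-methoxyflavanone | COc1cc2c(c(O)c1Oc1ccc(I)cc1)C(=O)C[C@@H](c1ccc(OCc3ccccc3)cc1)O2 | intermediate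
15 | 1-(2,4,6-trihydroxyphenyl)ethanone | CC(=O)c1c(O)cc(O)cc1O | starting material
16 | 1-[2,4-bis(benzyloxy)-6-hydroxyphenyl]ethanone | CC(=O)c1c(O)cc(OCc2ccccc2)cc1OCc1ccccc1 | intermediate
17 | (E)-1-[2,4-bis(benzyloxy)-6-hydroxyphenyl]-3-(dimethylamino)prop-2-en-1-one | CN(C)/C=C/C(=O)c1c(O)cc(OCc2ccccc2)cc1OCc1ccccc1 | intermediate (not isolated)
18 | 5,7-bis(benzyloxy)-4H-chromen-4-one | O=c1ccoc2cc(OCc3ccccc3)cc(OCc3ccccc3)c12 | intermediate
19 | [5,7-bis(benzyloxy)-4-oxo-4H-chromen-2-yl]zinc chloride (as its LiCl complex) | O=c1cc([Zn]Cl)oc2cc(OCc3ccccc3)cc(OCc3ccccc3)c12 | intermediate (not isolated)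
20 | (2S)-2-[4-(benzyloxy)phenyl]-6-{4-[5,7-bis(benzyloxy)-4-oxo-4H-chromen-2-yl]phenoxy}-5-hydroxy-7-methoxychroman-4-one | COc1cc2c(c(O)c1Oc1ccc(-c3cc(=O)c4c(OCc5ccccc5)cc(OCc5ccccc5)cc4o3)cc1)C(=O)C[C@@H](c1ccc(OCc3ccccc3)cc1)O2 | intermediate
21 | (2S)-6-[4-(5,7-dihydroxy-4-oxo-4H-chromen-2-yl)phenoxy]-5-hydroxy-2-(4-hydroxyphenyl)-7-methoxychroman-4-one | COc1cc2c(c(O)c1Oc1ccc(-c3cc(=O)c4c(O)cc(O)cc4o3)cc1)C(=O)C[C@@H](c1ccc(O)cc1)O2 | target

**Step count and least certain steps**

Total: 10 steps. Longest linear sequence: 6 steps (steps 1, 2, 3, 6, 9, 10). The dienophile branch (steps 4, 5) and the chromone branch (steps 7, 8) are shorter and converge at steps 6 and 9.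

Step 6 (key step).
- What may go wrong: the β-oxygenated bromoenone may be too poor a dienophile, so the diene decomposes or is protodesilylated before it adds. The 2-aryloxy group is a counter-directing donor on the diene and may erode regioselectivity. A stepwise addition followed by β-elimination of O1 would open ring C. Halophilic loss of bromine would leave an adduct that cannot aromatise. Loss of silanol instead of methanol would give the 5-methyl ether, which a chelation-controlled BCl3 demethylation would bring back to 14.
- Fallback (known reaction types only): it draws on no intermediate before 14; it sets out from commercial 4-hydroxy-3,5-dimethoxybenzaldehyde and (4-iodophenyl)boronic acid, the boron counterpart of 1, and comes back to the route at 14. Copper-mediated Chan–Lam O-arylation (Cu(OAc)2, pyridine, 4 Å MS, CH2Cl2, air) of the hindered phenol should give 4-(4-iodophenoxy)-3,5-dimethoxybenzaldehyde F1. Baeyer–Villiger oxidation with mCPBA should give 4-(4-iodophenoxy)-3,5-dimethoxyphenyl formate F2, and methanolysis (K2CO3, MeOH) the phenol 4-(4-iodophenoxy)-3,5-dimethoxyphenol F3. Friedel–Crafts acetylation ortho to the hydroxyl (Ac2O, BF3·OEt2) should give 1-[6-hydroxy-3-(4-iodophenoxy)-2,4-dimethoxyphenyl]ethanone F4. The amide acetal then gives (E)-3-(dimethylamino)-1-[6-hydroxy-3-(4-iodophenoxy)-2,4-dimethoxyphenyl]prop-2-en-1-one F5, and acid closes it to 6-(4-iodophenoxy)-5,7-dimethoxy-4H-chromen-4-one F6. Asymmetric conjugate addition of [4-(benzyloxy)phenyl]boronic acid, catalysed by Pd(OCOCF3)2 with the t-BuPyOx antipode that delivers the 2S product (NH4PF6, water, 1,2-dichloroethane, 60 °C; the cycle stays at divalent palladium and should leave the C–I bond alone), would give (S)-4'-O-benzyl-6-(4-iodophenoxy)-5,7-dimethoxyflavanone F7. Chelation-controlled demethylation of the peri methoxy group (BCl3, 1.1 equiv, CH2Cl2, −78 °C) would give 14.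

Step 3.
- What may go wrong: competing attack of the amide base at the aryl iodide, incomplete γ-deprotonation of the crowded acrylate, or hydrolysis of the non-distillable diene on handling.
- Fallback: it sets out from 3 and comes back at 14, replacing steps 2 and 3. Soft enolisation of 3 with Me3SiOTf/Et3N (2.2 equiv each, Et2O, 0 °C) avoids any strong base and should give 2-(4-iodophenoxy)-1-methoxy-1,3-bis(trimethylsilyloxy)buta-1,3-diene F8. Cycloaddition of F8 with 11 as in step 6 would pass through the adduct (2S)-2-[4-(benzyloxy)phenyl]-4a-bromo-6-(4-iodophenoxy)-5-methoxy-5,7-bis(trimethylsilyloxy)-2,3,4a,5,8,8a-hexahydro-4H-chromen-4-one F9. Aromatisation and acid work-up would give (S)-4'-O-benzyl-5,7-dihydroxy-6-(4-iodophenoxy)flavanone F10. Base-free methylation of the more acidic, non-chelated 7-OH with Me3SiCHN2 in PhMe–MeOH would then give 14.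

Step 9.
- What may go wrong: metalation of 18 at C3'' instead of C2'' (to be checked by iodine quench of an aliquot), protonation of the organozinc by the phenol of 14, or partial ring opening and reclosure of the flavanone in the presence of the liberated amine, with loss of enantiopurity.
- Fallback: it sets out from 18 and comes back at 20. Intermediate 19 is trapped with Bu3SnCl and the product purified free of amine to give 5,7-bis(benzyloxy)-2-(tributylstannyl)-4H-chromen-4-one F11. F11 is coupled with 14 under neutral Stille conditions (Pd(PPh3)4, CuI, DMF, 50 °C), which tolerate the free phenol and contain no base.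

Step 10.
- What may go wrong: over-reduction of the flavone double bond or the C4 ketone, or hydrogenolytic opening of ring C at the benzylic C2–O1 bond before the last benzyl ether has gone.
- Fallback: it sets out from 20 and comes back at 21. A non-reductive Lewis-acid debenzylation (BCl3, pentamethylbenzene as cation trap, CH2Cl2, −78 °C) is expected to spare the non-chelated 7-OMe at that temperature; it makes no new compound (F0).

**Further compounds**

F1 | step 6 | 4-(4-iodophenoxy)-3,5-dimethoxybenzaldehyde | COc1cc(C=O)cc(OC)c1Oc1ccc(I)cc1
F2 | step 6 | 4-(4-iodophenoxy)-3,5-dimethoxyphenyl formate | COc1cc(OC=O)cc(OC)c1Oc1ccc(I)cc1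
F3 | step 6 | 4-(4-iodophenoxy)-3,5-dimethoxyphenol | COc1cc(O)cc(OC)c1Oc1ccc(I)cc1
F4 | step 6 | 1-[6-hydroxy-3-(4-iodophenoxy)-2,4-dimethoxyphenyl]ethanone | CC(=O)c1c(O)cc(OC)c(Oc2ccc(I)cc2)c1OC
F5 | step 6 | (E)-3-(dimethylamino)-1-[6-hydroxy-3-(4-iodophenoxy)-2,4-dimethoxyphenyl]prop-2-en-1-one | CN(C)/C=C/C(=O)c1c(O)cc(OC)c(Oc2ccc(I)cc2)c1OC
F6 | step 6 | 6-(4-iodophenoxy)-5,7-dimethoxy-4H-chromen-4-one | COc1cc2occc(=O)c2c(OC)c1Oc1ccc(I)cc1
F7 | step 6 | (S)-4'-O-benzyl-6-(4-iodophenoxy)-5,7-dimethoxyflavanone | COc1cc2c(c(OC)c1Oc1ccc(I)cc1)C(=O)C[C@@H](c1ccc(OCc3ccccc3)cc1)O2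
F8 | step 3 | 2-(4-iodophenoxy)-1-methoxy-1,3-bis(trimethylsilyloxy)buta-1,3-diene | C=C(O[Si](C)(C)C)C(Oc1ccc(I)cc1)=C(OC)O[Si](C)(C)C
F9 | step 3 | (2S)-2-[4-(benzyloxy)phenyl]-4a-bromo-6-(4-iodophenoxy)-5-methoxy-5,7-bis(trimethylsilyloxy)-2,3,4a,5,8,8a-hexahydro-4H-chromen-4-one | C[Si](C)(C)OC1=C(Oc2ccc(I)cc2)C(OC)(O[Si](C)(C)C)C2(Br)C(=O)C[C@@H](c3ccc(OCc4ccccc4)cc3)OC2C1
F10 | step 3 | (S)-4'-O-benzyl-5,7-dihydroxy-6-(4-iodophenoxy)flavanone | Oc1cc2c(c(O)c1Oc1ccc(I)cc1)C(=O)C[C@@H](c1ccc(OCc3ccccc3)cc1)O2
F11 | step 9 | 5,7-bis(benzyloxy)-2-(tributylstannyl)-4H-chromen-4-one | CCCC[Sn](CCCC)(CCCC)c1cc(=O)c2c(OCc3ccccc3)cc(OCc3ccccc3)cc2o1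
F0 | step 10 | none | none
A1 | alternative 1 | 2-(ethynyloxy)-1,3-dimethoxy-5-(methoxymethoxy)benzene | COCOc1cc(OC)c(OC#C)c(OC)c1
A2 | alternative 1 | methyl 2-oxo-2H-pyran-5-carboxylate | COC(=O)C1=COC(=O)C=C1
A3 | alternative 1 | methyl 4-[2,6-dimethoxy-4-(methoxymethoxy)phenoxy]benzoate | COCOc1cc(OC)c(Oc2ccc(C(=O)OC)cc2)c(OC)c1
A4 | alternative 2 | 5-[2-(6-{4-[4-(benzyloxy)-2,6-dimethoxyphenoxy]phenyl}-4-oxo-4H-pyran-2-yl)acetyl]-2,2-dimethyl-1,3-dioxane-4,6-dione | COc1cc(OCc2ccccc2)cc(OC)c1Oc1ccc(-c2cc(=O)cc(CC(=O)C3C(=O)OC(C)(C)OC3=O)o2)cc1
A5 | alternative 2 | 2-{4-[4-(benzyloxy)-2,6-dimethoxyphenoxy]phenyl}-5,7-dihydroxy-4H-chromen-4-one | COc1cc(OCc2ccccc2)cc(OC)c1Oc1ccc(-c2cc(=O)c3c(O)cc(O)cc3o2)cc1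
A6 | alternative 3 | 3-{4-[2,6-dimethoxy-4-(methoxymethoxy)phenoxy]phenyl}prop-2-ynoic acid | COCOc1cc(OC)c(Oc2ccc(C#CC(=O)O)cc2)c(OC)c1
A7 | alternative 3 | 3,5-bis(benzyloxy)-2-(trimethylsilyl)phenyl trifluoromethanesulfonate | C[Si](C)(C)c1c(OCc2ccccc2)cc(OCc2ccccc2)cc1OS(=O)(=O)C(F)(F)F
A8 | alternative 3 | 5,7-bis(benzyloxy)-2-{4-[2,6-dimethoxy-4-(methoxymethoxy)phenoxy]phenyl}-4H-chromen-4-one | COCOc1cc(OC)c(Oc2ccc(-c3cc(=O)c4c(OCc5ccccc5)cc(OCc5ccccc5)cc4o3)cc2)c(OC)c1
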